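**Plan**

- Retrosynthesis: the O3-benzyl group is removed last. Ring A is cut at C4a–C5 and C8–C8a, which excises C5–C6–C7–C8 with all four oxygens as dimethyl squarate and leaves C4a=C8a as the C5=C6 bond of a 3-benzyloxy-2-aryl-γ-pyrone. The pyrone is cut at C3–C4 and O1–C8a, and its ketone precursor at C2–C1'.
- Forward: ring B is bought, ring C (the γ-pyrone) is built second, and ring A is formed last by thermal ring expansion of a 4-pyranyl-4-methoxycyclobutenone (4π opening, 6π closure, tautomerisation).
- Enabling feature: C5(OH), C6(OMe), C7(OMe), C8(OMe) are four contiguous oxygenated ring-A carbons with C5–O and C8–O para, which is the C4O4 pattern of squaric acid, fused to a γ-pyrone C=C.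
- Differentiation: the ketene carbonyl becomes the free, C4=O-chelated 5-OH and the methylated carbinol becomes 8-OMe, so the one free phenol among the ring-A ethers is programmed and no selective demethylation is needed.
- Stereochemistry: the target has no stereocentre. The transient elements (C4 of 10, the Z-alkene of 11, C4a of 12) vanish on aromatisation.

Key step: step 4

Remark: the target is achiral, so "single enantiomer" needs no control. Compounds 1, 2, 4 and 7 are taken as catalogue compounds.

**Step 1**
Reactants: 1 2-(benzyloxy)-N-methoxy-N-methylacetamide; 2 (4-methoxyphenyl)magnesium bromide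
Product: 3 2-(benzyloxy)-1-(4-methoxyphenyl)ethan-1-one
Conditions: THF, 0 °C; then 1 M HCl
Reagents that add atoms: none
Why: Weinreb ketone synthesis, in which the chelated tetrahedral magnesium adduct should prevent over-addition and release the ketone only on acidic work-up.

**Step 2**
Reactants: 3 2-(benzyloxy)-1-(4-methoxyphenyl)ethan-1-one; 4 (E)-3-ethoxyprop-2-enoyl chloride
Product: 6 3-(benzyloxy)-2-(4-methoxyphenyl)-4H-pyran-4-one, via diketone 5 (not isolated)
Conditions: MgBr2·OEt2, i-Pr2NEt, CH2Cl2, 0 °C to rt; then TFA, CH2Cl2, rt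
Reagents that add atoms: none
Why: soft-enolisation C-acylation of the chelating α-alkoxy ketone should give the 1,3-diketone, whose aryl-ketone enol oxygen then adds to the β-ethoxy enone carbon and expels ethanol (acid-mediated γ-pyrone cyclocondensation).

**Step 3**
Reactants: 6 3-(benzyloxy)-2-(4-methoxyphenyl)-4H-pyran-4-one; 7 dimethyl squarate (3,4-dimethoxycyclobut-3-ene-1,2-dione)
Product: 10 4-[5-(benzyloxy)-6-(4-methoxyphenyl)-4-oxo-4H-pyran-2-yl]-2,3,4-trimethoxycyclobut-2-en-1-one (racemic), via lithiated pyranone 8 (not isolated), via lithium alkoxide 9 (not isolated)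
Conditions: TMPH, n-BuLi, THF, 0 °C; 6, −78 °C; 7, −78 °C; MeOTf (1.1 equiv), −78 to −20 °C; aq. NaHCO3
Reagents that add atoms: methyl trifluoromethanesulfonate, COS(=O)(=O)C(F)(F)F
Why: kinetic deprotonation by the hindered amide should occur at the sp2 C6–H next to the ring oxygen (C2 is blocked by the aryl group), as in the C2-lithiation of 3-substituted chromones, and 1,2-addition of the vinyllithium to one squarate carbonyl followed by O-methylation of the tertiary alkoxide is standard cyclobutenone chemistry; the new quaternary centre is racemic and is destroyed in step 4.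

**Step 4**
Reactants: 10 4-[5-(benzyloxy)-6-(4-methoxyphenyl)-4-oxo-4H-pyran-2-yl]-2,3,4-trimethoxycyclobut-2-en-1-one
Product: 13 3-(benzyloxy)-5-hydroxy-6,7,8-trimethoxy-2-(4-methoxyphenyl)-4H-chromen-4-one, via dienylketene 11 (not isolated), via cyclohexadienone 12 (not isolated)
Conditions: toluene (degassed), 110 °C, Ar
Reagents that add atoms: none
Why: thermal conrotatory 4π ring opening of the cyclobutenone (C1–C4 cleavage) should give the (Z)-dienylketene 11, whose ketene carbon closes onto C5 of the pyranone in a 6π electrocyclisation to give 12, and enolisation of the C4a–H then aromatises ring A. The closest known reaction type is the thermal ring expansion of 4-alkenyl- and 4-(hetero)aryl-4-alkoxycyclobutenones to phenols and hydroquinone monoethers (Moore-type rearrangement). Ring A is closed by the 6π electrocyclisation, which forms the C5–C4a bond, the C8–C8a bond having been made in step 3. No stereocentre survives, since C4 of 10 and C4a of 12 both become sp2. The step needs inward rotation of the pyranyl group, which the donor 4-methoxy group secures by rotating outward, and it needs the ketene not to be trapped internally, which the methylated carbinol oxygen secures by excluding furanone formation. Regiochemistry is fixed by the substrate: C5 is the only pyranone carbon within reach and is the nucleophilic α-carbon of the vinylogous ester, matched to the electrophilic ketene carbon, and the ketene oxygen ends as 5-OH while the three methoxy groups end at C6, C7 and C8.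

**Step 5**
Reactants: 13 3-(benzyloxy)-5-hydroxy-6,7,8-trimethoxy-2-(4-methoxyphenyl)-4H-chromen-4-one
Product: 14 3,5-dihydroxy-6,7,8-trimethoxy-2-(4-methoxyphenyl)-4H-chromen-4-one
Conditions: H2 (1 atm), 10% Pd/C, EtOAc, rt
Reagents that add atoms: none
Why: hydrogenolysis of the 3-O-benzyl ether should proceed cleanly because the tetrasubstituted C2=C3 bond of the chromone, the aryl methyl ethers and the chelated phenol are inert under these conditions.

**Compound list**

1 | 2-(benzyloxy)-N-methoxy-N-methylacetamide | CON(C)C(=O)COCc1ccccc1 | starting material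
2 | (4-methoxyphenyl)magnesium bromide | COc1ccc([Mg]Br)cc1 | starting material
3 | 2-(benzyloxy)-1-(4-methoxyphenyl)ethan-1-one | COc1ccc(cc1)C(=O)COCc1ccccc1 | intermediate
4 | (E)-3-ethoxyprop-2-enoyl chloride | CCO/C=C/C(Cl)=O | starting material
5 | (E)-2-(benzyloxy)-5-ethoxy-1-(4-methoxyphenyl)pent-4-ene-1,3-dione | CCO/C=C/C(=O)C(OCc1ccccc1)C(=O)c1ccc(OC)cc1 | intermediate (not isolated)
6 | 3-(benzyloxy)-2-(4-methoxyphenyl)-4H-pyran-4-one | COc1ccc(cc1)-c1occc(=O)c1OCc1ccccc1 | intermediate
7 | dimethyl squarate (3,4-dimethoxycyclobut-3-ene-1,2-dione) | COC1=C(OC)C(=O)C1=O | starting material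
8 | [5-(benzyloxy)-6-(4-methoxyphenyl)-4-oxo-4H-pyran-2-yl]lithium | [Li]c1cc(=O)c(OCc2ccccc2)c(-c2ccc(OC)cc2)o1 | intermediate (not isolated)
9 | lithium 1-[5-(benzyloxy)-6-(4-methoxyphenyl)-4-oxo-4H-pyran-2-yl]-2,3-dimethoxy-4-oxocyclobut-2-en-1-olate | [Li+].[O-]C1(c2cc(=O)c(OCc3ccccc3)c(-c3ccc(OC)cc3)o2)C(OC)=C(OC)C1=O | intermediate (not isolated)
10 | 4-[5-(benzyloxy)-6-(4-methoxyphenyl)-4-oxo-4H-pyran-2-yl]-2,3,4-trimethoxycyclobut-2-en-1-one (racemic) | COC1(c2cc(=O)c(OCc3ccccc3)c(-c3ccc(OC)cc3)o2)C(OC)=C(OC)C1=O | intermediate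
11 | (3Z)-4-[5-(benzyloxy)-6-(4-methoxyphenyl)-4-oxo-4H-pyran-2-yl]-2,3,4-trimethoxybuta-1,3-dien-1-one | CO/C(C(OC)=C=O)=C(\OC)c1cc(=O)c(OCc2ccccc2)c(-c2ccc(OC)cc2)o1 | intermediate (not isolated)
12 | 3-(benzyloxy)-6,7,8-trimethoxy-2-(4-methoxyphenyl)-4aH-chromene-4,5-dione (racemic at C4a) | O=C1C(OC)=C(OC)C(OC)=C2OC(c3ccc(OC)cc3)=C(OCc3ccccc3)C(=O)C12 | intermediate (not isolated)
13 | 3-(benzyloxy)-5-hydroxy-6,7,8-trimethoxy-2-(4-methoxyphenyl)-4H-chromen-4-one | COc1ccc(-c2oc3c(OC)c(OC)c(OC)c(O)c3c(=O)c2OCc2ccccc2)cc1 | intermediate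
14 | 3,5-dihydroxy-6,7,8-trimethoxy-2-(4-methoxyphenyl)-4H-chromen-4-one (3,5-dihydroxy-6,7,8,4'-tetramethoxyflavone) | COc1ccc(-c2oc3c(OC)c(OC)c(OC)c(O)c3c(=O)c2O)cc1 | target

**Totals**

Total step count: 5. Longest linear sequence: 5 steps (1/2 → 3 → 6 → 10 → 13 → 14).

**Steps most likely to fail**

Step 3. Deprotonation may not stay confined to C6–H: metalation at C5 or at the benzylic CH2, or addition of the amide to the pyranone, can compete, and the lithio species may self-condense before it meets 7. The fallback sets out from 6 and comes back to the route at 8. Zincation of 6 with TMPZnCl·LiCl (THF, 25 °C, no Lewis-acid additive, which should direct to the carbon next to the ring oxygen) should give [5-(benzyloxy)-6-(4-methoxyphenyl)-4-oxo-4H-pyran-2-yl]zinc chloride F1. Iodinolysis with I2 should give 3-(benzyloxy)-6-iodo-2-(4-methoxyphenyl)-4H-pyran-4-one F2, which can be purified free of any regioisomer. Iodine–lithium exchange (n-BuLi, THF/Et2O, −100 °C) should then generate 8 regiospecifically and without an amide base, and 7 and MeOTf are added as in step 3.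

Step 4. The ketene may be consumed by dimerisation or adventitious nucleophiles faster than it closes onto the pyranone carbon, or the pyranone may degrade on prolonged heating. The fallback sets out from 7 and comes back to the route at 14; it forms ring A first on a simple enol ether and builds the heterocycle afterwards by classical means. 1-Methoxyvinyllithium (methyl vinyl ether, t-BuLi, THF) is added to 7 and the alkoxide is methylated with MeOTf to give 2,3,4-trimethoxy-4-(1-methoxyethenyl)cyclobut-2-en-1-one F3. Thermolysis in toluene should give 2,3,4,5-tetramethoxyphenol F4. Fries-type ortho-acylation with methoxyacetic acid in BF3·OEt2 at its only free position should give 1-(2-hydroxy-3,4,5,6-tetramethoxyphenyl)-2-methoxyethan-1-one F5. Allan–Robinson condensation (4-methoxybenzoic anhydride, sodium 4-methoxybenzoate, 180 °C) should give 3,5,6,7,8-pentamethoxy-2-(4-methoxyphenyl)-4H-chromen-4-one F6. Chelation-controlled cleavage of the two methyl ethers flanking the C4 carbonyl (AlBr3, MeCN, 0 °C to rt) should then give 14.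

Step 2. The magnesium enolate of 3 may be O-acylated or acylated twice, the acryloyl chloride may oligomerise, or the diketone may cyclise sluggishly. The fallback sets out from 2 and comes back to the route at 6; the pyranone ring is bought rather than built and the aryl group is attached by cross-coupling. Commercial 3-hydroxy-4H-pyran-4-one is brominated next to the enolic hydroxyl (NBS, MeCN, 0 °C) to 2-bromo-3-hydroxy-4H-pyran-4-one F7 and benzylated (BnBr, K2CO3, DMF) to 3-(benzyloxy)-2-bromo-4H-pyran-4-one F8. Grignard reagent 2 is transmetalated with ZnCl2 to (4-methoxyphenyl)zinc chloride F9, and Negishi coupling of F8 with F9 (Pd(PPh3)4, THF, 50 °C) should give 6.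

**Further compounds**

F1 | step 3 | [5-(benzyloxy)-6-(4-methoxyphenyl)-4-oxo-4H-pyran-2-yl]zinc chloride | Cl[Zn]c1cc(=O)c(OCc2ccccc2)c(-c2ccc(OC)cc2)o1
F2 | step 3 | 3-(benzyloxy)-6-iodo-2-(4-methoxyphenyl)-4H-pyran-4-one | Ic1cc(=O)c(OCc2ccccc2)c(-c2ccc(OC)cc2)o1
F3 | step 4 | 2,3,4-trimethoxy-4-(1-methoxyethenyl)cyclobut-2-en-1-one | COC(=C)C1(OC)C(OC)=C(OC)C1=O
F4 | step 4 | 2,3,4,5-tetramethoxyphenol | COc1cc(O)c(OC)c(OC)c1OC
F5 | step 4 | 1-(2-hydroxy-3,4,5,6-tetramethoxyphenyl)-2-methoxyethan-1-one | COCC(=O)c1c(O)c(OC)c(OC)c(OC)c1OC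
F6 | step 4 | 3,5,6,7,8-pentamethoxy-2-(4-methoxyphenyl)-4H-chromen-4-one | COc1ccc(-c2oc3c(OC)c(OC)c(OC)c(OC)c3c(=O)c2OC)cc1
F7 | step 2 | 2-bromo-3-hydroxy-4H-pyran-4-one | O=c1ccoc(Br)c1O
F8 | step 2 | 3-(benzyloxy)-2-bromo-4H-pyran-4-one | O=c1ccoc(Br)c1OCc1ccccc1
F9 | step 2 | (4-methoxyphenyl)zinc chloride | COc1ccc([Zn]Cl)cc1
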